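Ring numbering: C1 (side chain C7–C11), C2 (angelate), C3 (OH), C4–C5 (epoxide, methyl on C4), C6 (angelate). The ring is read as a cyclohexene, the C4–C5 epoxide being a masked alkene, and is cut at C2–C3 and C6–C1. One chelation-controlled endo Diels–Alder reaction between a 1,4-dioxygenated 2-methylbutadiene (C3–C6) and a (Z)-β-angeloyloxy enone (C1–C2) that already carries the whole side chain forms both bonds and sets C1, C2, C3 and C6; the free C8 hydroxyl steers the face. The all-cis adduct is epimeric at C6, which a Mitsunobu esterification with angelic acid inverts. Hydroxyl-directed epoxidation ends the route.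

Key step: step 6

Remark: angeloyl (Ang) = (Z)-2-methylbut-2-enoyl; tBu-box = 2,2'-(propane-2,2-diyl)bis[(4S)-4-tert-butyl-4,5-dihydro-1,3-oxazole]; the copper bis(oxazoline) catalyst of step 1 is assumed to give the 8S alcohol and the D-fructose-derived ketone of step 11 the 10R epoxide, as their usual models predict (the mirror-image ligand or ketone would be used otherwise).

Step 1
Reactants: 1 ethyl glyoxylate; 2 3-methylbut-1-ene
Product: 3 ethyl (2S)-2-hydroxy-5-methylhex-4-enoate
Conditions: [Cu((S,S)-tBu-box)](SbF6)2 (10 mol %), CH2Cl2, 0 °C to rt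
Reagents that add atoms: none
Why: Catalytic asymmetric glyoxylate-ene reaction in which the terminal CH2 of 2 adds to the chelated aldehyde with transfer of the isopropyl methine hydrogen, giving the trisubstituted alkene directly; C8 (S) is set by the chiral copper bis(oxazoline) complex, which shields one face of the bound glyoxylate.

Step 2
Reactants: 3 ethyl (2S)-2-hydroxy-5-methylhex-4-enoate
Product: 5 (4S)-4-hydroxy-7-methyloct-6-en-1-yn-3-one, via Weinreb amide 4 (not isolated)
Conditions: MeNHOMe·HCl, iPrMgCl, THF, −20 °C; then HC≡CMgBr, 0 °C; aq. NH4Cl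
Reagents that add atoms: ethynylmagnesium bromide, C#C[Mg]Br (N,O-dimethylhydroxylamine hydrochloride, CNOC.Cl, supplies the amide nitrogen of 4 only)
Why: One-pot Weinreb ketone synthesis, in which the magnesium amide converts the ester into 4 and its stable magnesium chelate takes up one ethynyl group and releases the ynone only on quench; the C8 magnesium alkoxide is inert and C8 is not epimerised.

Step 3
Reactants: 5 (4S)-4-hydroxy-7-methyloct-6-en-1-yn-3-one; 6 angelic acid
Product: 7 (1Z,4S)-4-hydroxy-7-methyl-3-oxoocta-1,6-dien-1-yl (Z)-2-methylbut-2-enoate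
Conditions: iPr2NEt (0.2 equiv), CH2Cl2, −20 °C
Reagents that add atoms: none
Why: Base-catalysed conjugate addition (oxa-Michael) of the carboxylate to the terminal ynone, whose anti course (protonation of the allenolate on the side away from the carboxylate) should give the (Z)-enol ester as the kinetic product at low temperature, while the hydroxyl stays protonated in the acid buffer and should not cyclise.

Step 4
Reactants: 8 (tert-butyldimethylsilyloxy)acetaldehyde; 9 2-(triphenylphosphoranylidene)propanal
Product: 10 (E)-4-(tert-butyldimethylsilyloxy)-2-methylbut-2-enal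
Conditions: toluene, 80 °C
Reagents that add atoms: none
Why: Wittig olefination with a stabilised ylide, which is (E)-selective and leaves the product enal unreactive toward a second olefination.

Step 5
Reactants: 10 (E)-4-(tert-butyldimethylsilyloxy)-2-methylbut-2-enal
Product: 12 (1E,3E)-4-(tert-butyldimethylsilyloxy)-2-methylbuta-1,3-dien-1-yl 2-(trimethylsilyl)ethyl carbonate, via potassium dienolate 11 (not isolated)
Conditions: KN(SiMe3)2, THF, −78 °C; then 4-nitrophenyl 2-(trimethylsilyl)ethyl carbonate, −78 to 0 °C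
Reagents that add atoms: 4-nitrophenyl 2-(trimethylsilyl)ethyl carbonate, C[Si](C)(C)CCOC(=O)Oc1ccc(cc1)[N+](=O)[O-]
Why: γ-Deprotonation of the enal to the extended dienolate and O-acylation by the activated carbonate (dienyl carbonate synthesis), the s-trans enal giving the 1E enol carbonate and allylic strain with the 2-methyl group favouring the 3E silyl enol ether.

Step 6
Reactants: 7 (1Z,4S)-4-hydroxy-7-methyl-3-oxoocta-1,6-dien-1-yl (Z)-2-methylbut-2-enoate; 12 (1E,3E)-4-(tert-butyldimethylsilyloxy)-2-methylbuta-1,3-dien-1-yl 2-(trimethylsilyl)ethyl carbonate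
Product: 13 2-angeloyloxy-6-(tert-butyldimethylsilyloxy)-1-[(2S)-2-hydroxy-5-methylhex-4-enoyl]-4-methyl-3-[2-(trimethylsilyl)ethoxycarbonyloxy]cyclohex-4-ene (overview numbering; substituents on C1/C2/C3/C6 all cis)
Conditions: MgBr2·OEt2 (1.2 equiv), 12 (1.5 equiv), CH2Cl2, −40 to 0 °C
Reagents that add atoms: none
Why: Normal-demand Diels–Alder reaction, concerted but asynchronous, between electron-rich diene 12 (ring atoms C3–C6) and enone 7 (C1=C2), whose ketone and C8 hydroxyl are held in a five-membered magnesium chelate; the closest known reactions are chelation-controlled cycloadditions of α'-hydroxy enones and MgBr2-mediated reactions of silyloxy dienes. The single ring formed, cyclohexene C1–C6, closes by intermolecular suprafacial [4+2] addition that makes C2–C3 and C6–C1 in the same event. C1 and C2 become cis because the (Z) geometry of 7 is transferred; the (1E,3E) geometry of 12 places the C3 and C6 oxygens cis to each other, and the endo transition state (chelated carbonyl under C4–C5) places both cis to the C1 acyl group, so the all-cis adduct results. The absolute sense comes from C8: allylic strain keeps the (Z)-enone s-cis, the chelate is coplanar with it, and the C9 chain blocks one face so that the diene adds to the face carrying the C8 hydrogen. Regioselectivity is needed and is secured by two concordant effects in 12, the silyloxy group on C6 and the methyl on C4, which make C3 the nucleophilic terminus that bonds to the β-carbon C2, the carbonate on C3 being only a weak donor. Endo and facial selectivity are the two points at risk; the (Z)-enol ester is used cold to avoid isomerisation.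

Step 7
Reactants: 13 the all-cis cyclohexenyl ketone
Product: 14 2-angeloyloxy-6-(tert-butyldimethylsilyloxy)-1-[(3S)-3-hydroxy-6-methylhepta-1,5-dien-2-yl]-4-methyl-3-[2-(trimethylsilyl)ethoxycarbonyloxy]cyclohex-4-ene (all cis)
Conditions: Zn, CH2Br2, TiCl4, THF/CH2Cl2, 0 °C to rt
Reagents that add atoms: dibromomethane, BrCBr
Why: Takai–Lombardo methylenation, a non-basic titanium–zinc methylene transfer that should convert the hindered, enolisable ketone into the C7=CH2 alkene without β-elimination of the C2 and C6 oxygen groups or epimerisation at C1 and C8, and that tolerates esters, the carbonate, the silyl ether and the free hydroxyl.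

Step 8
Reactants: 14 the allylic alcohol
Product: 16 2-angeloyloxy-1-[(3S)-3-angeloyloxy-6-methylhepta-1,5-dien-2-yl]-6-(tert-butyldimethylsilyloxy)-4-methyl-3-[2-(trimethylsilyl)ethoxycarbonyloxy]cyclohex-4-ene (all cis), via lithium alkoxide 15 (not isolated)
Conditions: LiN(SiMe3)2, THF, −78 °C; then angelic anhydride, −78 to −20 °C
Reagents that add atoms: angelic anhydride, C/C=C(/C)C(=O)OC(=O)/C(C)=C\C
Why: O-Acylation of the preformed lithium alkoxide by the anhydride, which proceeds with retention at C8 and, with no nucleophilic catalyst present, should not isomerise the angeloyl group to tigloyl.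

Step 9
Reactants: 16 the C6 silyl ether
Product: 17 2-angeloyloxy-1-[(3S)-3-angeloyloxy-6-methylhepta-1,5-dien-2-yl]-6-hydroxy-4-methyl-3-[2-(trimethylsilyl)ethoxycarbonyloxy]cyclohex-4-ene (all cis)
Conditions: HF·pyridine, pyridine, THF, 0 °C to rt
Reagents that add atoms: none
Why: Fluoride-mediated desilylation, in which buffered HF cleaves the silicon–oxygen bond of the silyl ether but not the carbon-bound silicon of the 2-(trimethylsilyl)ethyl carbonate, the esters or the alkenes.

Step 10
Reactants: 17 the all-cis C6 alcohol; 6 angelic acid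
Product: 18 2,6-bis(angeloyloxy)-1-[(3S)-3-angeloyloxy-6-methylhepta-1,5-dien-2-yl]-4-methyl-3-[2-(trimethylsilyl)ethoxycarbonyloxy]cyclohex-4-ene (C6 oxygen trans to the C1/C2/C3 substituents)
Conditions: PPh3, diisopropyl azodicarboxylate, toluene, 0 °C to rt
Reagents that add atoms: none
Why: Mitsunobu esterification, in which angelate displaces the allylic C6 oxyphosphonium by SN2 from the open face opposite the three cis substituents, so that one step inverts C6 to the configuration of the target and installs the third angelate.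

Step 11
Reactants: 18 the tris-angelate
Product: 19 2,6-bis(angeloyloxy)-1-{(3S)-3-angeloyloxy-4-[(2R)-3,3-dimethyloxiran-2-yl]but-1-en-2-yl}-4-methyl-3-[2-(trimethylsilyl)ethoxycarbonyloxy]cyclohex-4-ene
Conditions: 1,2:4,5-di-O-isopropylidene-β-D-erythro-hexo-2,3-diulopyranose (Shi ketone, 0.3 equiv), KHSO5 (Oxone), K2CO3, Bu4NHSO4, MeCN/CH2(OMe)2/aq. Na2B4O7 buffer, 0 °C
Reagents that add atoms: potassium peroxymonosulfate, OOS(=O)(=O)[O-].[K+]
Why: Shi asymmetric epoxidation, in which the chiral dioxirane attacks the electron-rich, unhindered C10=C11 alkene in preference to the ring alkene (flanked and deactivated by two allylic oxygens), the 1,1-disubstituted alkene and the angelates, and sets C10 (R) through its spiro transition state.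

Step 12
Reactants: 19 the C3 carbonate
Product: 20 2,6-bis(angeloyloxy)-1-{(3S)-3-angeloyloxy-4-[(2R)-3,3-dimethyloxiran-2-yl]but-1-en-2-yl}-3-hydroxy-4-methylcyclohex-4-ene
Conditions: Bu4NF, AcOH (1:1), THF, 0 °C to rt
Reagents that add atoms: none
Why: Fluoride-induced β-elimination of the 2-(trimethylsilyl)ethyl carbonate, which releases the C3 hydroxyl with loss of ethene and CO2, while the acetic acid buffer should suppress angeloyl migration from O2 to O3 and spare the epoxide.

Step 13
Reactants: 20 the C3 allylic alcohol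
Product: 21 the target, CNP0147918.1
Conditions: VO(acac)2 (5 mol %), tBuOOH, CH2Cl2, 0 °C to rt
Reagents that add atoms: tert-butyl hydroperoxide, CC(C)(C)OO
Why: Vanadium-catalysed hydroxyl-directed epoxidation (Sharpless–Michaelson type), in which the vanadate ester of the C3 hydroxyl delivers oxygen to the same face of C4=C5, also the face away from the C6 ester, giving the cis-epoxy alcohol and leaving alkenes not allylic to a free hydroxyl untouched.

Compound list
1 | ethyl glyoxylate | CCOC(=O)C=O | starting material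
2 | 3-methylbut-1-ene | C=CC(C)C | starting material
3 | ethyl (2S)-2-hydroxy-5-methylhex-4-enoate | CCOC(=O)[C@@H](O)CC=C(C)C | intermediate
4 | (2S)-2-hydroxy-N-methoxy-N,5-dimethylhex-4-enamide (Weinreb amide) | CON(C)C(=O)[C@@H](O)CC=C(C)C | intermediate
5 | (4S)-4-hydroxy-7-methyloct-6-en-1-yn-3-one | C#CC(=O)[C@@H](O)CC=C(C)C | intermediate
6 | angelic acid, (Z)-2-methylbut-2-enoic acid | C/C=C(/C)C(=O)O | starting material
7 | (1Z,4S)-4-hydroxy-7-methyl-3-oxoocta-1,6-dien-1-yl (Z)-2-methylbut-2-enoate | C/C=C(/C)C(=O)O/C=C\C(=O)[C@@H](O)CC=C(C)C | intermediate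
8 | (tert-butyldimethylsilyloxy)acetaldehyde | O=CCO[Si](C)(C)C(C)(C)C | starting material
9 | 2-(triphenylphosphoranylidene)propanal | CC(C=O)=P(c1ccccc1)(c1ccccc1)c1ccccc1 | starting material
10 | (E)-4-(tert-butyldimethylsilyloxy)-2-methylbut-2-enal | O=C/C(C)=C/CO[Si](C)(C)C(C)(C)C | intermediate
11 | potassium (1E,3E)-4-(tert-butyldimethylsilyloxy)-2-methylbuta-1,3-dien-1-olate | [K+].[O-]/C=C(C)/C=C/O[Si](C)(C)C(C)(C)C | intermediate
12 | (1E,3E)-4-(tert-butyldimethylsilyloxy)-2-methylbuta-1,3-dien-1-yl 2-(trimethylsilyl)ethyl carbonate | C[Si](C)(C)CCOC(=O)O/C=C(C)/C=C/O[Si](C)(C)C(C)(C)C | intermediate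
13 | all-cis Diels–Alder adduct: cyclohex-4-ene with 1-[(2S)-2-hydroxy-5-methylhex-4-enoyl], 2-angeloyloxy, 3-[2-(trimethylsilyl)ethoxycarbonyloxy], 4-methyl, 6-(tert-butyldimethylsilyloxy) | O=C([C@H]1[C@@H](OC(=O)/C(C)=C\C)[C@@H](OC(=O)OCC[Si](C)(C)C)C(C)=C[C@H]1O[Si](C)(C)C(C)(C)C)[C@@H](O)CC=C(C)C | intermediate
14 | as 13 with the ketone replaced by C7=CH2: 1-[(3S)-3-hydroxy-6-methylhepta-1,5-dien-2-yl] | C=C([C@H]1[C@@H](OC(=O)/C(C)=C\C)[C@@H](OC(=O)OCC[Si](C)(C)C)C(C)=C[C@H]1O[Si](C)(C)C(C)(C)C)[C@@H](O)CC=C(C)C | intermediate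
15 | lithium C8 alkoxide of 14 | C=C([C@H]1[C@@H](OC(=O)/C(C)=C\C)[C@@H](OC(=O)OCC[Si](C)(C)C)C(C)=C[C@H]1O[Si](C)(C)C(C)(C)C)[C@@H]([O-])CC=C(C)C.[Li+] | intermediate
16 | C8 angelate of 14 (C2 and C8 angelates, C3 carbonate, C6 silyl ether, all cis on the ring) | C=C([C@H]1[C@@H](OC(=O)/C(C)=C\C)[C@@H](OC(=O)OCC[Si](C)(C)C)C(C)=C[C@H]1O[Si](C)(C)C(C)(C)C)[C@H](CC=C(C)C)OC(=O)/C(C)=C\C | intermediate
17 | C6 alcohol (6-OH cis to the C1, C2 and C3 substituents) | C=C([C@H]1[C@@H](OC(=O)/C(C)=C\C)[C@@H](OC(=O)OCC[Si](C)(C)C)C(C)=C[C@H]1O)[C@H](CC=C(C)C)OC(=O)/C(C)=C\C | intermediate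
18 | tris-angelate with inverted C6 (6-OAng trans to the C1, C2 and C3 substituents) | C=C([C@H]1[C@@H](OC(=O)/C(C)=C\C)[C@@H](OC(=O)OCC[Si](C)(C)C)C(C)=C[C@@H]1OC(=O)/C(C)=C\C)[C@H](CC=C(C)C)OC(=O)/C(C)=C\C | intermediate
19 | (10R)-10,11-epoxide of 18 | C=C([C@H]1[C@@H](OC(=O)/C(C)=C\C)[C@@H](OC(=O)OCC[Si](C)(C)C)C(C)=C[C@@H]1OC(=O)/C(C)=C\C)[C@H](C[C@H]1OC1(C)C)OC(=O)/C(C)=C\C | intermediate
20 | C3 allylic alcohol (carbonate removed) | C=C([C@H]1[C@@H](OC(=O)/C(C)=C\C)[C@@H](O)C(C)=C[C@@H]1OC(=O)/C(C)=C\C)[C@H](C[C@H]1OC1(C)C)OC(=O)/C(C)=C\C | intermediate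
21 | CNP0147918.1: 2,6,8-tris(angeloyloxy)-4,5:10,11-diepoxy-3-hydroxybisabol-7(14)-ene skeleton, ring epoxide cis to 3-OH, (8S,10R) | C=C([C@H]1[C@@H](OC(=O)/C(C)=C\C)[C@@H](O)[C@@]2(C)O[C@H]2[C@@H]1OC(=O)/C(C)=C\C)[C@H](C[C@H]1OC1(C)C)OC(=O)/C(C)=C\C | target

Total step count: 13. Longest linear sequence: 11 steps (1, 2, 3, 6, 7, 8, 9, 10, 11, 12, 13).

Steps most likely to fail

Step 6. The magnesium chelate may not hold, which would show as erosion of facial or endo selectivity, as migration of the angeloyl group from the enol oxygen to the free C8 hydroxyl, or as decay of the diene under the Lewis acid. The fallback moves stereocontrol from the substrate to a reagent and sets out from 7. The C8 hydroxyl is first esterified with angelic anhydride under Sc(OTf)3 catalysis (MeCN, −20 °C) to the bis-angelate dienophile F1. F1 is then combined with 12 under the triflimide-activated oxazaborolidine made from α,α-diphenylprolinol and o-tolylboroxine (Tf2NH, CH2Cl2, −78 °C; the enantiomer that exposes the Re face of C1), which should give the all-cis ketone adduct F2. Methylenation of F2 with Zn, CH2Br2 and TiCl4 comes back to the route at 16.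

Step 3. The kinetic (Z)-enol ester may isomerise to the (E)-isomer, or the hydroxyl may close onto the ynone to a furanone. The fallback sets out from 5 and fixes the geometry through a halide. Anti-hydroiodination with NaI in AcOH should give the configurationally stable (Z)-β-iodo enone F3. Silver angelate, AgO2CC(CH3)=CHCH3 (from 6 and Ag2O), in toluene then replaces iodide by addition–elimination with retention and comes back at 7.

Step 10. The activated C6 alcohol may eliminate toward the conjugated triene, or the ester may form with retention through an acyloxyphosphonium. The fallback sets out from 17 and inverts C6 by oxidation and reduction. Dess–Martin periodinane (NaHCO3, CH2Cl2) gives the cyclohexenone F4. Catecholborane under the B-methyl oxazaborolidine from diphenylprolinol (the enantiomer that delivers hydride syn to the C1 side chain) should give the C6-epimeric alcohol F5. Acylation of F5 with LiN(SiMe3)2 and angelic anhydride as in step 8 comes back at 18.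

Further compounds
F1 | step 6 | (1Z,4S)-7-methyl-3-oxoocta-1,6-diene-1,4-diyl bis[(Z)-2-methylbut-2-enoate] | C/C=C(/C)C(=O)O/C=C\C(=O)[C@H](CC=C(C)C)OC(=O)/C(C)=C\C
F2 | step 6 | all-cis Diels–Alder adduct carrying the C8 angelate (ketone at C7) | O=C([C@H]1[C@@H](OC(=O)/C(C)=C\C)[C@@H](OC(=O)OCC[Si](C)(C)C)C(C)=C[C@H]1O[Si](C)(C)C(C)(C)C)[C@H](CC=C(C)C)OC(=O)/C(C)=C\C
F3 | step 3 | (1Z,4S)-4-hydroxy-1-iodo-7-methylocta-1,6-dien-3-one | I/C=C\C(=O)[C@@H](O)CC=C(C)C
F4 | step 10 | C6 ketone (cyclohex-4-en-6-one) derived from 17 | C=C([C@H]1[C@@H](OC(=O)/C(C)=C\C)[C@@H](OC(=O)OCC[Si](C)(C)C)C(C)=CC1=O)[C@H](CC=C(C)C)OC(=O)/C(C)=C\C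
F5 | step 10 | C6-epimeric alcohol (6-OH trans to the C1 side chain) | C=C([C@H]1[C@@H](OC(=O)/C(C)=C\C)[C@@H](OC(=O)OCC[Si](C)(C)C)C(C)=C[C@@H]1O)[C@H](CC=C(C)C)OC(=O)/C(C)=C\C
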